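The retrosynthesis cuts the ester bond between the feruloyl carbonyl and the C2–CH2O oxygen, traces the C3=C4 alkene back to a C4 ketone, and then cuts C4–C4a and O1–C8a of ring B together.
Enabling feature: C2 with O1, its methyl, its CH2O arm and C3 is the carbon skeleton of (R)-citramalic acid. A carbonyl at C4 stands ortho to C8a of ring A, so the C2 alkoxide can displace a fluorine at C8a.
Forward, ring A is bought as 4'-fluoro-3'-methoxyacetophenone with the acetyl masked as a dioxolane. Ring B then arises in one flask by acylating the ortho-fluoro aryllithium with the citramalate-derived hydroxy lactone, followed by intramolecular SNAr.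
The feruloyl chain (phenol as TBS ether) is attached while C4 is still a ketone, so no free CH2OH can later bridge to a C4 cation. Reduction, acid dehydration with ketal hydrolysis, and desilylation finish the target.
The only stereocentre, C2 (R), is carried unchanged from (R)-citramalic acid, and the E alkene comes from ferulic acid.

Key step: step 4

Remark: C2 of the target reads as R from the SMILES. The CIP order O > CH2O > C3 > CH3 corresponds to O > CO2H > CH2CO2H > CH3 in citramalic acid, so the descriptor stays R in every intermediate. (R)-Citramalic acid is assumed to be commercial and enantiopure.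

Step 1
Reactants: 1 (R)-citramalic acid
Product: 2 dimethyl (R)-citramalate
Conditions: MeOH, H2SO4 (cat.), 50 °C
Reagents that add atoms: methanol, CO
Why: Fischer esterification of both carboxyl groups under mild acid should leave the tertiary carbinol, and with it the stereocentre, untouched.

Step 2
Reactants: 2 dimethyl (R)-citramalate
Product: 4 (R)-4-hydroxy-4-methyldihydrofuran-2(3H)-one, via diol ester 3 (not isolated)
Conditions: BH3·SMe2 (1.05 equiv), NaBH4 (5 mol %), THF, 0 °C → rt; MeOH quench; p-TsOH·H2O (cat.), CH2Cl2, rt
Reagents that add atoms: none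
Why: In this hydroxyl-directed chemoselective borane reduction the tertiary OH binds borane as an alkoxyborane which, activated by catalytic NaBH4, delivers hydride through a five-membered cyclic array to the adjacent ester only, and the γ-hydroxy ester 3 then lactonises under acid (5-exo-trig acyl substitution) without involving the stereocentre.

Step 3
Reactants: 5 4'-fluoro-3'-methoxyacetophenone
Product: 6 2-(4-fluoro-3-methoxyphenyl)-2-methyl-1,3-dioxolane
Conditions: HOCH2CH2OH, p-TsOH·H2O (cat.), toluene, reflux, Dean–Stark trap
Reagents that add atoms: ethylene glycol, OCCO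
Why: Acid-catalysed ketalisation with azeotropic removal of water masks the acetyl group, which would otherwise be attacked or enolised by the organolithium in step 4 and reduced in step 7.

Step 4
Reactants: 6 2-(4-fluoro-3-methoxyphenyl)-2-methyl-1,3-dioxolane; 4 (R)-4-hydroxy-4-methyldihydrofuran-2(3H)-one
Product: 11 (R)-2-(hydroxymethyl)-8-methoxy-2-methyl-6-(2-methyl-1,3-dioxolan-2-yl)chroman-4-one, via aryllithium 7 (not isolated), via lactone lithium alkoxide 8 (not isolated), via dilithium lactolate 9 (not isolated), via keto dialkoxide 10 (not isolated)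
Conditions: 6 (2.1 equiv), n-BuLi (2.05 equiv), N,N,N',N'',N''-pentamethyldiethylenetriamine (PMDTA), THF, −78 °C; 4 (1.0 equiv) in THF, −78 °C; N,N'-dimethylpropyleneurea (DMPU), −78 → 0 °C; sat aq NH4Cl, 0 °C
Reagents that add atoms: none
Why: n-BuLi complexed by PMDTA removes the most acidic ring proton of 6, the one next to fluorine (the proton between OMe and the ketal carbon is shielded), and aryllithium 7 resists LiF loss at −78 °C; its first equivalent converts 4 into alkoxide 8, whose charge discourages α-deprotonation and rules out β-elimination, and the second adds to the lactone carbonyl to give lactolate 9, which keeps the ketone masked until no aryllithium is left. On warming, 9 opens to keto dialkoxide 10, in which the new C4 carbonyl lies ortho to the C8a–F bond, so the tertiary C2 alkoxide adds to C8a to give a Meisenheimer adduct with the charge on the C4 oxygen and LiF is expelled, which forms C4–C4a and O1–C8a in one flask. The closest known reaction types are the mono-addition of organolithiums to γ-lactones and the intramolecular SNAr of alkoxides on 2-fluoroaryl ketones that gives chroman-4-ones, and the step only runs them one after the other without isolation. Ring B closes as a six-membered ring by addition–elimination at the sp2 carbon C8a, formally 6-endo-trig on the vinylogous acyl fluoride F–C8a=C4a–C4=O with the breaking C–F bond outside the ring. No stereocentre is created, and C2 keeps the R configuration of 4 because none of its four bonds is made or broken. The step needs closure by the tertiary rather than the primary alkoxide, which ring size (six against seven) and the geminal substitution at C2 secure, and it needs SNAr to outrun retro-aldol cleavage of 10 and E1cB opening of 11, for which DMPU and PMDTA free the alkoxide from its lithium chelate with the C4 carbonyl and the mixture is quenched at 0 °C as soon as 10 is consumed.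

Step 5
Reactants: 12 (E)-ferulic acid
Product: 14 (E)-3-[4-(tert-butyldimethylsilyloxy)-3-methoxyphenyl]prop-2-enoic acid, via bis-silyl derivative 13 (not isolated)
Conditions: TBSCl (2.3 equiv), imidazole, DMF, rt; AcOH–THF–H2O, rt
Reagents that add atoms: tert-butyldimethylsilyl chloride (TBSCl), CC(C)(C)[Si](C)(C)Cl
Why: Imidazole-promoted silylation covers both acidic OH groups, and aqueous AcOH then hydrolyses the far more labile silyl ester selectively, leaving the aryl silyl ether and the E alkene intact.

Step 6
Reactants: 11 (R)-2-(hydroxymethyl)-8-methoxy-2-methyl-6-(2-methyl-1,3-dioxolan-2-yl)chroman-4-one; 14 (E)-3-[4-(tert-butyldimethylsilyloxy)-3-methoxyphenyl]prop-2-enoic acid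
Product: 15 [(2R)-8-methoxy-2-methyl-6-(2-methyl-1,3-dioxolan-2-yl)-4-oxochroman-2-yl]methyl (E)-3-[4-(tert-butyldimethylsilyloxy)-3-methoxyphenyl]prop-2-enoate
Conditions: DCC, 4-(dimethylamino)pyridine (cat.), CH2Cl2, 0 °C → rt
Reagents that add atoms: none
Why: Steglich esterification acylates the neopentyl-type primary alcohol under nearly neutral conditions that spare the ketal, the silyl ether and the base-sensitive chromanone, and it removes the free CH2OH that could otherwise trap the C4 cation of step 8 as a bridged ether.

Step 7
Reactants: 15 the chroman-4-one ester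
Product: 16 [(2R,4RS)-4-hydroxy-8-methoxy-2-methyl-6-(2-methyl-1,3-dioxolan-2-yl)chroman-2-yl]methyl (E)-3-[4-(tert-butyldimethylsilyloxy)-3-methoxyphenyl]prop-2-enoate (mixture of C4 epimers)
Conditions: NaBH4, THF–MeOH, 0 °C
Reagents that add atoms: none
Why: Borohydride 1,2-reduction takes the only free ketone (the acetyl is ketalised and the cinnamate ester is inert at 0 °C), and the new C4 centre needs no control because it becomes sp2 in step 8.

Step 8
Reactants: 16 the chroman-4-ol ester
Product: 18 [(2R)-6-acetyl-8-methoxy-2-methyl-2H-chromen-2-yl]methyl (E)-3-[4-(tert-butyldimethylsilyloxy)-3-methoxyphenyl]prop-2-enoate, via chromene ketal 17 (not isolated)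
Conditions: p-TsOH·H2O (0.1 equiv), toluene, 60 °C, dark; then THF–H2O, rt
Reagents that add atoms: water, O
Why: Acid-catalysed E1 dehydration of the benzylic C4 alcohol (cation stabilised by O1, proton loss possible only from C3) should give the conjugated 2H-chromene while ring A is still electron-rich, the same acid in wet THF then hydrolyses the dioxolane, and C2 should stay R because the acyloxymethyl group disfavours C2–O1 heterolysis and moderate temperature and darkness avoid electrocyclic ring opening.

Step 9
Reactants: 18 the O-TBS-protected target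
Product: 19 [(2R)-6-acetyl-8-methoxy-2-methyl-2H-chromen-2-yl]methyl (E)-3-(4-hydroxy-3-methoxyphenyl)prop-2-enoate (CNP0168033.1)
Conditions: TBAF, AcOH, THF, 0 °C
Reagents that add atoms: none
Why: Fluoride-induced cleavage of an aryl silyl ether, buffered with AcOH so that no basic phenoxide or fluoride builds up, is fast at 0 °C and should spare the cinnamate ester, the aryl ketone and the chromene.

Compound list
1 | (R)-citramalic acid, (2R)-2-hydroxy-2-methylbutanedioic acid | OC(=O)C[C@@](C)(O)C(=O)O | starting material
2 | dimethyl (R)-citramalate | COC(=O)C[C@@](C)(O)C(=O)OC | intermediate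
3 | methyl (R)-3,4-dihydroxy-3-methylbutanoate | COC(=O)C[C@@](C)(O)CO | intermediate
4 | (R)-4-hydroxy-4-methyldihydrofuran-2(3H)-one | O=C1C[C@@](C)(O)CO1 | intermediate
5 | 4'-fluoro-3'-methoxyacetophenone | CC(=O)c1ccc(F)c(OC)c1 | starting material
6 | 2-(4-fluoro-3-methoxyphenyl)-2-methyl-1,3-dioxolane | CC1(OCCO1)c1ccc(F)c(OC)c1 | intermediate
7 | [2-fluoro-3-methoxy-5-(2-methyl-1,3-dioxolan-2-yl)phenyl]lithium | [Li]c1cc(C2(C)OCCO2)cc(OC)c1F | intermediate
8 | lithium alkoxide of 4, lithium (R)-3-methyl-5-oxooxolan-3-olate | O=C1C[C@@](C)(O[Li])CO1 | intermediate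
9 | dilithium salt of (4R)-2-[2-fluoro-3-methoxy-5-(2-methyl-1,3-dioxolan-2-yl)phenyl]-4-methyloxolane-2,4-diol (lactol carbon unassigned) | [Li]OC1(C[C@@](C)(O[Li])CO1)c1cc(C2(C)OCCO2)cc(OC)c1F | intermediate
10 | dilithium salt of (R)-1-[2-fluoro-3-methoxy-5-(2-methyl-1,3-dioxolan-2-yl)phenyl]-3,4-dihydroxy-3-methylbutan-1-one | O=C(C[C@@](C)(O[Li])CO[Li])c1cc(C2(C)OCCO2)cc(OC)c1F | intermediate
11 | (R)-2-(hydroxymethyl)-8-methoxy-2-methyl-6-(2-methyl-1,3-dioxolan-2-yl)chroman-4-one | OC[C@@]1(C)CC(=O)c2cc(C3(C)OCCO3)cc(OC)c2O1 | intermediate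
12 | (E)-ferulic acid | COc1cc(/C=C/C(=O)O)ccc1O | starting material
13 | tert-butyldimethylsilyl (E)-3-[4-(tert-butyldimethylsilyloxy)-3-methoxyphenyl]prop-2-enoate | COc1cc(/C=C/C(=O)O[Si](C)(C)C(C)(C)C)ccc1O[Si](C)(C)C(C)(C)C | intermediate
14 | (E)-3-[4-(tert-butyldimethylsilyloxy)-3-methoxyphenyl]prop-2-enoic acid | COc1cc(/C=C/C(=O)O)ccc1O[Si](C)(C)C(C)(C)C | intermediate
15 | [(2R)-8-methoxy-2-methyl-6-(2-methyl-1,3-dioxolan-2-yl)-4-oxochroman-2-yl]methyl (E)-4-O-TBS-ferulate | COc1cc(/C=C/C(=O)OC[C@@]2(C)CC(=O)c3cc(C4(C)OCCO4)cc(OC)c3O2)ccc1O[Si](C)(C)C(C)(C)C | intermediate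
16 | [(2R,4RS)-4-hydroxy-8-methoxy-2-methyl-6-(2-methyl-1,3-dioxolan-2-yl)chroman-2-yl]methyl (E)-4-O-TBS-ferulate, C4 epimers | COc1cc(/C=C/C(=O)OC[C@@]2(C)CC(O)c3cc(C4(C)OCCO4)cc(OC)c3O2)ccc1O[Si](C)(C)C(C)(C)C | intermediate
17 | [(2R)-8-methoxy-2-methyl-6-(2-methyl-1,3-dioxolan-2-yl)-2H-chromen-2-yl]methyl (E)-4-O-TBS-ferulate | COc1cc(/C=C/C(=O)OC[C@@]2(C)C=Cc3cc(C4(C)OCCO4)cc(OC)c3O2)ccc1O[Si](C)(C)C(C)(C)C | intermediate
18 | [(2R)-6-acetyl-8-methoxy-2-methyl-2H-chromen-2-yl]methyl (E)-4-O-TBS-ferulate | COc1cc(/C=C/C(=O)OC[C@@]2(C)C=Cc3cc(C(C)=O)cc(OC)c3O2)ccc1O[Si](C)(C)C(C)(C)C | intermediate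
19 | [(2R)-6-acetyl-8-methoxy-2-methyl-2H-chromen-2-yl]methyl (E)-3-(4-hydroxy-3-methoxyphenyl)prop-2-enoate | COc1cc(/C=C/C(=O)OC[C@@]2(C)C=Cc3cc(C(C)=O)cc(OC)c3O2)ccc1O | target

Total step count: 9
Longest linear sequence: 7 steps (1, 2, 4, 6, 7, 8, 9)

Steps most likely to fail

Step 4. Three processes threaten it:
- proton transfer from the lactone α-CH2 to the aryllithium in place of addition;
- retro-aldol fragmentation of the tertiary β-alkoxy ketone during warming;
- erosion of configurational purity by reversible base-induced opening of the chromanone.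

The fallback separates the two bond formations and removes all acidic protons from the acyl donor. It sets out from 4 and 6 and returns at 11. Lactone 4 is opened with MeNH(OMe)·HCl and i-PrMgCl in THF to the Weinreb amide diol F1. Both hydroxyls are silylated with TESOTf and 2,6-lutidine to give the bis(triethylsilyl) ether F2. One equivalent of aryllithium 7, made from 6 as in step 4, is acylated by F2 through the chelated tetrahedral adduct to give the ketone F3. TBAF buffered with AcOH, which the ketal tolerates, liberates the keto diol F4. F4 is isolated and cyclised on its own with Cs2CO3 in DMF at rt. There the alkoxide is not held in a lithium chelate and no strong base remains once the fluoride has left, and the product is 11.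

Step 8. Acid may oligomerise the styrenyl ether, ionise the allylic C2–O1 bond with loss of configurational purity, or strip the silyl ether early. The fallback replaces the cationic dehydration by sulfonate activation and base-induced elimination. It sets out from 16 and returns at 18. MsCl and Et3N in CH2Cl2 at 0 °C give the C4 mesylate F5, which DBU eliminates in the same flask to chromene ketal 17, now isolated. Pyridinium p-toluenesulfonate in THF–H2O at rt then hydrolyses the dioxolane to 18.

Step 2. The hindered tertiary hydroxyl may capture borane too slowly, so the directing effect is lost and both esters are reduced. The fallback gives up site selectivity in the reduction and differentiates the termini afterwards. It sets out from 2 and returns at 4. LiAlH4 in THF reduces both esters to the triol F6. Acetone with p-TsOH·H2O ties the 1,2-diol into the five-membered acetonide alcohol F7, leaving only the distal primary hydroxyl free. 2,2,6,6-Tetramethylpiperidine-1-oxyl (cat.) with PhI(OAc)2 in MeCN–H2O oxidises it to the acetonide acid F8. Aqueous trifluoroacetic acid removes the acetonide, and the freed primary hydroxyl lactonises to 4.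

Further compounds
F1 | step 4 | (R)-3,4-dihydroxy-N-methoxy-N,3-dimethylbutanamide | CON(C)C(=O)C[C@@](C)(O)CO
F2 | step 4 | (R)-N-methoxy-N,3-dimethyl-3,4-bis(triethylsilyloxy)butanamide | CON(C)C(=O)C[C@@](C)(O[Si](CC)(CC)CC)CO[Si](CC)(CC)CC
F3 | step 4 | (R)-1-[2-fluoro-3-methoxy-5-(2-methyl-1,3-dioxolan-2-yl)phenyl]-3-methyl-3,4-bis(triethylsilyloxy)butan-1-one | O=C(C[C@@](C)(O[Si](CC)(CC)CC)CO[Si](CC)(CC)CC)c1cc(C2(C)OCCO2)cc(OC)c1F
F4 | step 4 | (R)-1-[2-fluoro-3-methoxy-5-(2-methyl-1,3-dioxolan-2-yl)phenyl]-3,4-dihydroxy-3-methylbutan-1-one | O=C(C[C@@](C)(O)CO)c1cc(C2(C)OCCO2)cc(OC)c1F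
F5 | step 8 | C4 methanesulfonate of 16 (C4 epimers) | COc1cc(/C=C/C(=O)OC[C@@]2(C)CC(OS(C)(=O)=O)c3cc(C4(C)OCCO4)cc(OC)c3O2)ccc1O[Si](C)(C)C(C)(C)C
F6 | step 2 | (R)-2-methylbutane-1,2,4-triol | OCC[C@@](C)(O)CO
F7 | step 2 | 2-[(R)-2,2,4-trimethyl-1,3-dioxolan-4-yl]ethanol | OCC[C@]1(C)COC(C)(C)O1
F8 | step 2 | 2-[(R)-2,2,4-trimethyl-1,3-dioxolan-4-yl]acetic acid | OC(=O)C[C@]1(C)COC(C)(C)O1
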